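**Retrosynthetic overview**
1. The oxirane comes last: outer-face epoxidation of the (4Z)-alkene of the macrocyclic butenolide.
2. Ten-membered carbocycle and butenolide form in one operation: electroreductive chromium/nickel C6–C7 closure of an enal–enol triflate seco-ester, then O6–C12 lactonization (carbocycle first, butenolide second, oxirane third).
3. The enol triflate unit (C7, C11–C13) is grown from a C7 carboxylic acid by Stille acylation, acetic acid addition and chelate-controlled triflation.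
4. C1–C2 comes from opening a butyrolactone (C1, C8–C10) with a (Z)-homoallyllithium made from but-2-yn-1-ol.
5. C8 is bought in (S)-5-[(trityloxy)methyl]butyrolactone (from L-glutamic acid); C10 is set from it on the lactone, C6 in the ring closure, C4/C5 in the epoxidation.

Assumption: (S)-5-[(trityloxy)methyl]dihydrofuran-2(3H)-one and methyl 2-(tributylstannyl)acrylate are purchased; atom labels C1–C15 follow germacrane numbering of the target (C6–O–C12 lactone, C8 methacrylate, C10 and C13 acetates).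

**Route**

Step 1
Reactants: 1 but-2-yn-1-ol
Product: 3 (Z)-3-iodobut-2-en-1-ol, via cyclic vinylalanate 2 (not isolated)
Conditions: NaAlH2(OCH2CH2OCH3)2, THF, 0 °C to rt; then I2, −78 to 0 °C
Reagents that add atoms: iodine, II
Why: Hydroxyl-directed trans-hydroalumination puts aluminium on C3 in a five-membered alkoxyalanate and iodinolysis with retention gives only the Z iodide (alkyne hydroalumination–iodination).

Step 2
Reactants: 3 (Z)-3-iodobut-2-en-1-ol
Product: 4 (Z)-tert-butyl[(3-iodobut-2-en-1-yl)oxy]diphenylsilane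
Conditions: t-BuPh2SiCl, imidazole, CH2Cl2, 0 °C to rt
Reagents that add atoms: tert-butyl(chloro)diphenylsilane, CC(C)(C)[Si](Cl)(c1ccccc1)c1ccccc1
Why: Silyl ether formation on a primary alcohol gives a group that survives organolithiums, chromic acid and acylations.

Step 3
Reactants: 4 (Z)-tert-butyl[(3-iodobut-2-en-1-yl)oxy]diphenylsilane
Product: 6 (Z)-5-[(tert-butyldiphenylsilyl)oxy]-3-methylpent-3-en-1-ol, via vinyllithium 5 (not isolated)
Conditions: t-BuLi (2 equiv), Et2O, −78 °C; then oxirane, −78 to 0 °C; aq. NH4Cl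
Reagents that add atoms: oxirane, C1CO1
Why: Iodine–lithium exchange keeps the alkene geometry and the vinyllithium opens oxirane (epoxide alkylation), so the new two-carbon arm ends cis to CH2OSi.

Step 4
Reactants: 6 (Z)-5-[(tert-butyldiphenylsilyl)oxy]-3-methylpent-3-en-1-ol
Product: 7 (Z)-tert-butyl[(5-iodo-3-methylpent-2-en-1-yl)oxy]diphenylsilane
Conditions: I2, PPh3, imidazole, CH2Cl2, 0 °C
Reagents that add atoms: iodine, II
Why: Appel-type iodination converts the primary homoallylic alcohol into the iodide without touching the alkene or the silyl ether.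

Step 5
Reactants: 8 (S)-5-[(trityloxy)methyl]dihydrofuran-2(3H)-one
Product: 10 (3R,5S)-3-methyl-5-[(trityloxy)methyl]dihydrofuran-2(3H)-one, via lithium enolate 9 (not isolated)
Conditions: LiN(iPr)2, THF, −78 °C; MeI, −78 to −40 °C
Reagents that add atoms: iodomethane, CI
Why: Lactone enolate alkylation occurs mainly anti to the CH2OTr group, and the epimer ratio does not matter because this centre is planarized again in step 6.

Step 6
Reactants: 10 (3R,5S)-3-methyl-5-[(trityloxy)methyl]dihydrofuran-2(3H)-one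
Product: 12 (3R,5S)-3-hydroxy-3-methyl-5-[(trityloxy)methyl]dihydrofuran-2(3H)-one, via potassium enolate 11 (not isolated)
Conditions: KN(SiMe3)2, THF, −78 °C; racemic 2-(phenylsulfonyl)-3-phenyloxaziridine, −78 °C; aq. NH4Cl
Reagents that add atoms: 2-(phenylsulfonyl)-3-phenyloxaziridine, O=S(=O)(N1OC1c1ccccc1)c1ccccc1
Why: Electrophilic enolate hydroxylation (Davis oxidation) takes place on the face opposite the bulky CH2OTr substituent, so oxygen enters trans and methyl ends cis to it, which fixes the future C10 as R under control of the purchased C8 centre.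

Step 7
Reactants: 7 (Z)-tert-butyl[(5-iodo-3-methylpent-2-en-1-yl)oxy]diphenylsilane; 12 (3R,5S)-3-hydroxy-3-methyl-5-[(trityloxy)methyl]dihydrofuran-2(3H)-one
Product: 15 (2S,4R,8Z)-10-[(tert-butyldiphenylsilyl)oxy]-2,4-dihydroxy-4,8-dimethyl-1-(trityloxy)dec-8-en-5-one, via alkyllithium 13 (not isolated), via dilithium lactolate 14 (not isolated)
Conditions: 7, t-BuLi (2 equiv), Et2O, −78 °C; then 12 pre-treated with LiN(SiMe3)2 (1 equiv), THF, −78 to −40 °C; aq. NH4Cl
Reagents that add atoms: none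
Why: The primary alkyllithium adds once to the lactone carbonyl because the tetrahedral lithium lactolate is stable at low temperature and the quaternary α-carbon cannot enolize (acyl substitution of a lactone by an organolithium), which forms C1–C2, frees O8 and leaves both stereocentres untouched.

Step 8
Reactants: 15 (2S,4R,8Z)-10-[(tert-butyldiphenylsilyl)oxy]-2,4-dihydroxy-4,8-dimethyl-1-(trityloxy)dec-8-en-5-one
Product: 17 (2S,4R,8Z)-4-acetoxy-10-[(tert-butyldiphenylsilyl)oxy]-4,8-dimethyl-5-oxo-1-(trityloxy)dec-8-en-2-yl 2-methylprop-2-enoate, via C8 monomethacrylate 16 (not isolated)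
Conditions: CH2=C(CH3)COCl, Et3N, DMAP (cat.), CH2Cl2, −20 °C; then Ac2O, DMAP, rt, 24 h
Reagents that add atoms: methacryloyl chloride, C=C(C)C(Cl)=O; acetic anhydride, CC(=O)OC(C)=O
Why: The secondary C8 hydroxyl (open form of the lactol) is acylated first by the acid chloride and the hindered tertiary C10 hydroxyl then by DMAP-activated acetic anhydride (Steglich-type acylation), so the two different esters go on in one flask.

Step 9
Reactants: 17 (2S,4R,8Z)-4-acetoxy-10-[(tert-butyldiphenylsilyl)oxy]-4,8-dimethyl-5-oxo-1-(trityloxy)dec-8-en-2-yl 2-methylprop-2-enoate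
Product: 18 (2S,4R,8Z)-4-acetoxy-10-[(tert-butyldiphenylsilyl)oxy]-4,8-dimethyl-2-[(2-methylprop-2-enoyl)oxy]-5-oxodec-8-enoic acid
Conditions: CrO3, H2SO4, H2O, acetone, 0 °C
Reagents that add atoms: water, O
Why: Aqueous chromic acid cleaves the acid-labile trityl ether and oxidizes the released primary alcohol to the acid (Jones oxidation), while the tert-butyldiphenylsilyl ether, the esters and the trisubstituted alkene are inert at 0 °C.

Step 10
Reactants: 18 (2S,4R,8Z)-4-acetoxy-10-[(tert-butyldiphenylsilyl)oxy]-4,8-dimethyl-2-[(2-methylprop-2-enoyl)oxy]-5-oxodec-8-enoic acid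
Product: 21 methyl (4S,6R,10Z)-6-acetoxy-2-(acetoxymethyl)-12-[(tert-butyldiphenylsilyl)oxy]-6,10-dimethyl-4-[(2-methylprop-2-enoyl)oxy]-3,7-dioxododec-10-enoate, via acid chloride 19 (not isolated), via 2-acylacrylate 20 (not isolated)
Conditions: (COCl)2, DMF (cat.), CH2Cl2, 0 °C; then methyl 2-(tributylstannyl)acrylate, Pd2(dba)3 (2.5 mol%), P(2-furyl)3, THF, 40 °C; then AcOH, NaOAc (cat.), rt
Reagents that add atoms: methyl 2-(tributylstannyl)acrylate, C=C(C(=O)OC)[Sn](CCCC)(CCCC)CCCC; acetic acid, CC(=O)O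
Why: Stille acylation of the α-stannylacrylate gives a 2-acylacrylate whose very electrophilic methylene takes up acetic acid by conjugate (oxa-Michael) addition, which installs C11, C12, C13 and the C13 acetate under neutral conditions that do not epimerize C8.

Step 11
Reactants: 21 methyl (4S,6R,10Z)-6-acetoxy-2-(acetoxymethyl)-12-[(tert-butyldiphenylsilyl)oxy]-6,10-dimethyl-4-[(2-methylprop-2-enoyl)oxy]-3,7-dioxododec-10-enoate
Product: 23 methyl (2Z,4S,6R,10Z)-6-acetoxy-2-(acetoxymethyl)-12-[(tert-butyldiphenylsilyl)oxy]-6,10-dimethyl-4-[(2-methylprop-2-enoyl)oxy]-7-oxo-3-{[(trifluoromethyl)sulfonyl]oxy}dodeca-2,10-dienoate, via chelated lithium enolate 22 (not isolated)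
Conditions: LiN(SiMe3)2 (1.05 equiv), THF, −78 °C; Tf2O, −78 °C
Reagents that add atoms: trifluoromethanesulfonic anhydride, O=S(=O)(OS(=O)(=O)C(F)(F)F)C(F)(F)F
Why: The lithium enolate of a 2-substituted 3-oxo ester is chelated between the enolate and ester oxygens, so O-sulfonylation at −78 °C gives the enol triflate with OTf cis to CO2Me (chelation-controlled enol triflate formation) before acetate can be expelled.

Step 12
Reactants: 23 (2Z)-enol triflate silyl ether
Product: 24 methyl (2Z,4S,6R,10Z)-6-acetoxy-2-(acetoxymethyl)-12-hydroxy-6,10-dimethyl-4-[(2-methylprop-2-enoyl)oxy]-7-oxo-3-{[(trifluoromethyl)sulfonyl]oxy}dodeca-2,10-dienoate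
Conditions: HF·pyridine, pyridine, THF, 0 °C to rt
Reagents that add atoms: none
Why: Buffered fluoride desilylation removes the silyl ether without touching the esters, the enol triflate or the ketone.

Step 13
Reactants: 24 (2Z)-enol triflate allylic alcohol
Product: 25 methyl (2Z,4S,6R,10Z)-6-acetoxy-2-(acetoxymethyl)-6,10-dimethyl-4-[(2-methylprop-2-enoyl)oxy]-7,12-dioxo-3-{[(trifluoromethyl)sulfonyl]oxy}dodeca-2,10-dienoate
Conditions: TEMPO (10 mol%), PhI(OAc)2, CH2Cl2, rt
Reagents that add atoms: none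
Why: Oxoammonium-mediated oxidation of the allylic alcohol gives the enal under neutral conditions that do not isomerize the Z alkene.

Step 14
Reactants: 25 (2Z,10Z)-enol triflate enal
Product: 27 (4Z,6S,8S,10R)-10,13-diacetoxy-8-[(2-methylprop-2-enoyl)oxy]-1-oxogermacra-4,7(11)-dien-6,12-olide, via ring-closed trimethylsilyl ether 26 (not isolated)
Conditions: undivided cell, Al anode, Ni-foam cathode, 2 mA; CrCl2 (20 mol%), NiCl2·MeOCH2CH2OMe (5 mol%), 2,9-dimethyl-1,10-phenanthroline (5 mol%), Me3SiCl (2.5 equiv), n-Bu4NPF6, DMF, rt, slow addition of 25 (final 2 mM); then 1 M HCl, THF, rt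
Reagents that add atoms: none
Why: Proposed new method: an electrocatalytic Nozaki–Hiyama–Kishi ring closure in which the cathode returns trivalent chromium to divalent chromium, zerovalent nickel inserts into the C7–OTf bond, the alkenyl group passes to chromium and adds 1,2 to the tethered Z-enal, Me3SiCl frees the chromium alkoxide and acid then closes the butenolide because C6–O sits cis to CO2Me; C6 is set because H8 eclipses C7=C11 to avoid A(1,3) strain with CH2OAc, which places C9 on one face so that the tether brings C5 in on that same face; the closest known reactions are the intermolecular electrochemical Nozaki–Hiyama–Kishi coupling of alkenyl halides or triflates with aldehydes and stoichiometric chromium-mediated macrocyclizations, neither shown for a ten-membered ring or a tetrasubstituted β-triflyloxy enoate.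

Step 15
Reactants: 27 (4Z,6S,8S,10R)-10,13-diacetoxy-8-[(2-methylprop-2-enoyl)oxy]-1-oxogermacra-4,7(11)-dien-6,12-olide
Product: 28 (4R,5S,6R,8S,10R)-10,13-diacetoxy-4,5-epoxy-8-[(2-methylprop-2-enoyl)oxy]-1-oxogermacr-7(11)-en-6,12-olide (CNP0172381.2)
Conditions: mCPBA (1.1 equiv), NaHCO3, CH2Cl2, 0 °C
Reagents that add atoms: 3-chloroperoxybenzoic acid, OOC(=O)c1cccc(Cl)c1
Why: Peracid epoxidation (Prilezhaev reaction) of the only electron-rich alkene occurs from the outer face of the ten-membered ring, anti to ring carbon C7 with H6 eclipsing the alkene to avoid A(1,3) strain with C3, which gives the cis-4,5-oxirane as 4R,5S.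

**Compound list**

1 | but-2-yn-1-ol | CC#CCO | starting material
2 | sodium 2,2-bis(2-methoxyethoxy)-3-methyl-2,5-dihydro-1,2-oxaluminol-2-uide (cyclic vinylalanate) | [Na+].CC1=CCO[Al-]1(OCCOC)OCCOC | intermediate (not isolated)
3 | (Z)-3-iodobut-2-en-1-ol | C/C(I)=C/CO | intermediate
4 | (Z)-tert-butyl[(3-iodobut-2-en-1-yl)oxy]diphenylsilane | C/C(I)=C/CO[Si](c1ccccc1)(c1ccccc1)C(C)(C)C | intermediate
5 | vinyllithium from 4, Li cis to CH2OSi | C/C([Li])=C/CO[Si](c1ccccc1)(c1ccccc1)C(C)(C)C | intermediate (not isolated)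
6 | (Z)-5-[(tert-butyldiphenylsilyl)oxy]-3-methylpent-3-en-1-ol | OCC/C(C)=C\CO[Si](c1ccccc1)(c1ccccc1)C(C)(C)C | intermediate
7 | (Z)-tert-butyl[(5-iodo-3-methylpent-2-en-1-yl)oxy]diphenylsilane | ICC/C(C)=C\CO[Si](c1ccccc1)(c1ccccc1)C(C)(C)C | intermediate
8 | (S)-5-[(trityloxy)methyl]dihydrofuran-2(3H)-one | O=C1CC[C@@H](COC(c2ccccc2)(c2ccccc2)c2ccccc2)O1 | starting material
9 | lithium enolate of 8 | [Li]OC1=CC[C@@H](COC(c2ccccc2)(c2ccccc2)c2ccccc2)O1 | intermediate (not isolated)
10 | (3R,5S)-3-methyl-5-[(trityloxy)methyl]dihydrofuran-2(3H)-one (major trans epimer) | O=C1[C@H](C)C[C@@H](COC(c2ccccc2)(c2ccccc2)c2ccccc2)O1 | intermediate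
11 | potassium enolate of 10 | [K]OC1=C(C)C[C@@H](COC(c2ccccc2)(c2ccccc2)c2ccccc2)O1 | intermediate (not isolated)
12 | (3R,5S)-3-hydroxy-3-methyl-5-[(trityloxy)methyl]dihydrofuran-2(3H)-one | O=C1[C@](C)(O)C[C@@H](COC(c2ccccc2)(c2ccccc2)c2ccccc2)O1 | intermediate
13 | (Z)-{5-[(tert-butyldiphenylsilyl)oxy]-3-methylpent-3-en-1-yl}lithium | [Li]CC/C(C)=C\CO[Si](c1ccccc1)(c1ccccc1)C(C)(C)C | intermediate (not isolated)
14 | dilithium lactolate from 12 and 13 (hemiketal carbon unassigned) | [Li]O[C@]1(C)C[C@@H](COC(c2ccccc2)(c2ccccc2)c2ccccc2)OC1(O[Li])CC/C(C)=C\CO[Si](c1ccccc1)(c1ccccc1)C(C)(C)C | intermediate (not isolated)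
15 | (2S,4R,8Z)-10-[(tert-butyldiphenylsilyl)oxy]-2,4-dihydroxy-4,8-dimethyl-1-(trityloxy)dec-8-en-5-one (open form; in equilibrium with its five-membered lactol) | c1ccccc1C(c1ccccc1)(c1ccccc1)OC[C@@H](O)C[C@@](C)(O)C(=O)CC/C(C)=C\CO[Si](c1ccccc1)(c1ccccc1)C(C)(C)C | intermediate
16 | (2S,4R,8Z)-10-[(tert-butyldiphenylsilyl)oxy]-4-hydroxy-4,8-dimethyl-5-oxo-1-(trityloxy)dec-8-en-2-yl 2-methylprop-2-enoate | c1ccccc1C(c1ccccc1)(c1ccccc1)OC[C@@H](OC(=O)C(C)=C)C[C@@](C)(O)C(=O)CC/C(C)=C\CO[Si](c1ccccc1)(c1ccccc1)C(C)(C)C | intermediate (not isolated)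
17 | (2S,4R,8Z)-4-acetoxy-10-[(tert-butyldiphenylsilyl)oxy]-4,8-dimethyl-5-oxo-1-(trityloxy)dec-8-en-2-yl 2-methylprop-2-enoate | c1ccccc1C(c1ccccc1)(c1ccccc1)OC[C@@H](OC(=O)C(C)=C)C[C@@](C)(OC(C)=O)C(=O)CC/C(C)=C\CO[Si](c1ccccc1)(c1ccccc1)C(C)(C)C | intermediate
18 | (2S,4R,8Z)-4-acetoxy-10-[(tert-butyldiphenylsilyl)oxy]-4,8-dimethyl-2-[(2-methylprop-2-enoyl)oxy]-5-oxodec-8-enoic acid | OC(=O)[C@@H](OC(=O)C(C)=C)C[C@@](C)(OC(C)=O)C(=O)CC/C(C)=C\CO[Si](c1ccccc1)(c1ccccc1)C(C)(C)C | intermediate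
19 | acid chloride of 18 | ClC(=O)[C@@H](OC(=O)C(C)=C)C[C@@](C)(OC(C)=O)C(=O)CC/C(C)=C\CO[Si](c1ccccc1)(c1ccccc1)C(C)(C)C | intermediate (not isolated)
20 | methyl (4S,6R,10Z)-6-acetoxy-12-[(tert-butyldiphenylsilyl)oxy]-6,10-dimethyl-2-methylidene-4-[(2-methylprop-2-enoyl)oxy]-3,7-dioxododec-10-enoate | C=C(C(=O)OC)C(=O)[C@@H](OC(=O)C(C)=C)C[C@@](C)(OC(C)=O)C(=O)CC/C(C)=C\CO[Si](c1ccccc1)(c1ccccc1)C(C)(C)C | intermediate (not isolated)
21 | methyl (4S,6R,10Z)-6-acetoxy-2-(acetoxymethyl)-12-[(tert-butyldiphenylsilyl)oxy]-6,10-dimethyl-4-[(2-methylprop-2-enoyl)oxy]-3,7-dioxododec-10-enoate (C2 epimers, keto–enol mixture) | COC(=O)C(COC(C)=O)C(=O)[C@@H](OC(=O)C(C)=C)C[C@@](C)(OC(C)=O)C(=O)CC/C(C)=C\CO[Si](c1ccccc1)(c1ccccc1)C(C)(C)C | intermediate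
22 | chelated lithium enolate of 21 (OLi cis to CO2Me) | COC(=O)/C(COC(C)=O)=C(\O[Li])[C@@H](OC(=O)C(C)=C)C[C@@](C)(OC(C)=O)C(=O)CC/C(C)=C\CO[Si](c1ccccc1)(c1ccccc1)C(C)(C)C | intermediate (not isolated)
23 | methyl (2Z,4S,6R,10Z)-6-acetoxy-2-(acetoxymethyl)-12-[(tert-butyldiphenylsilyl)oxy]-6,10-dimethyl-4-[(2-methylprop-2-enoyl)oxy]-7-oxo-3-{[(trifluoromethyl)sulfonyl]oxy}dodeca-2,10-dienoate | COC(=O)/C(COC(C)=O)=C(\OS(=O)(=O)C(F)(F)F)[C@@H](OC(=O)C(C)=C)C[C@@](C)(OC(C)=O)C(=O)CC/C(C)=C\CO[Si](c1ccccc1)(c1ccccc1)C(C)(C)C | intermediate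
24 | methyl (2Z,4S,6R,10Z)-6-acetoxy-2-(acetoxymethyl)-12-hydroxy-6,10-dimethyl-4-[(2-methylprop-2-enoyl)oxy]-7-oxo-3-{[(trifluoromethyl)sulfonyl]oxy}dodeca-2,10-dienoate | COC(=O)/C(COC(C)=O)=C(\OS(=O)(=O)C(F)(F)F)[C@@H](OC(=O)C(C)=C)C[C@@](C)(OC(C)=O)C(=O)CC/C(C)=C\CO | intermediate
25 | methyl (2Z,4S,6R,10Z)-6-acetoxy-2-(acetoxymethyl)-6,10-dimethyl-4-[(2-methylprop-2-enoyl)oxy]-7,12-dioxo-3-{[(trifluoromethyl)sulfonyl]oxy}dodeca-2,10-dienoate | COC(=O)/C(COC(C)=O)=C(\OS(=O)(=O)C(F)(F)F)[C@@H](OC(=O)C(C)=C)C[C@@](C)(OC(C)=O)C(=O)CC/C(C)=C\C=O | intermediate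
26 | methyl (4Z,6S,8S,10R)-10,13-diacetoxy-8-[(2-methylprop-2-enoyl)oxy]-1-oxo-6-[(trimethylsilyl)oxy]germacra-4,7(11)-dien-12-oate, C6 cis to CO2Me across C7=C11 | C=C(C)C(=O)O[C@H]1C[C@@](C)(OC(C)=O)C(=O)CC/C(C)=C\[C@H](O[Si](C)(C)C)/C1=C(/COC(C)=O)C(=O)OC | intermediate (not isolated)
27 | (4Z,6S,8S,10R)-10,13-diacetoxy-8-[(2-methylprop-2-enoyl)oxy]-1-oxogermacra-4,7(11)-dien-6,12-olide | C=C(C)C(=O)O[C@H]1C[C@@](C)(OC(C)=O)C(=O)CC/C(C)=C\[C@@H]2OC(=O)C(COC(C)=O)=C12 | intermediate
28 | (4R,5S,6R,8S,10R)-10,13-diacetoxy-4,5-epoxy-8-[(2-methylprop-2-enoyl)oxy]-1-oxogermacr-7(11)-en-6,12-olide | C=C(C)C(=O)O[C@H]1C[C@@](C)(OC(C)=O)C(=O)CC[C@@]2(C)O[C@H]2[C@@H]2OC(=O)C(COC(C)=O)=C12 | target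

**Step count and risks**

Total step count: 15 (steps 1–4 give iodide 7, steps 5–6 give lactone 12, steps 7–15 are common). Longest linear sequence: 13 steps (1–4, then 7–15).

Most likely to fail, step 14 (the proposed electrochemical ring closure). A ten-membered ring has to close through a hindered tetrasubstituted alkenyl–metal species, the enal or the methacrylate may be reduced at the cathode, and the C6 selectivity rests on a model. The fallback uses known chemistry and sets out from 25: a stoichiometric Nozaki–Hiyama–Kishi macrocyclization without current or chlorosilane (CrCl2, 8 equiv, NiCl2, 0.1 equiv, degassed DMSO/THF, 2 mM) gives after aqueous work-up the ring-closed hydroxy ester F1. F1 is lactonized in a separate operation with pyridinium p-toluenesulfonate in CH2Cl2, and the route is rejoined at 27.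

Second, step 11 (chelate-controlled enol triflation). The enolate can expel the β-acetate, or the acetate carbonyl can compete for lithium and erode the geometry. The fallback makes the geometry irrelevant and sets out from 21: triflation without chelation control (Tf2O, iPr2NEt, CH2Cl2) gives 23 mixed with the (2E) enol triflate F2. The mixture is carried through the conditions of steps 12 and 13 to the (2E) allylic alcohol F3 and the (2E) enal F4. Ring closure as in step 14 then gives 27 from the Z series and, from F4, the non-lactonizable hydroxy ester F5 (C6–OH trans to CO2Me). Irradiation of F5 at 300 nm in MeCN (photochemical E/Z isomerization of a γ-hydroxy enoate with lactonization of the cis isomer) converts it into 27, where the route is rejoined.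

Third, step 15 (facial selectivity of the epoxidation), which depends on the conformation of the macrocycle. If the peracid attacks the other face, the fallback sets out from 27: NBS in aqueous THF gives the bromohydrin F6 (bromonium on the outer face, water anti at the tertiary C4). Ag2O in CH2Cl2 then closes the oxirane by displacement of bromide at C5 with inversion, which places the epoxide oxygen on the face opposite to direct peracid attack and rejoins the route at 28.

**Further compounds**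

F1 | step 14 | methyl (4Z,6S,8S,10R)-10,13-diacetoxy-6-hydroxy-8-[(2-methylprop-2-enoyl)oxy]-1-oxogermacra-4,7(11)-dien-12-oate, C6 cis to CO2Me | C=C(C)C(=O)O[C@H]1C[C@@](C)(OC(C)=O)C(=O)CC/C(C)=C\[C@H](O)/C1=C(/COC(C)=O)C(=O)OC
F2 | step 11 | (2E) isomer of 23 | COC(=O)/C(COC(C)=O)=C(/OS(=O)(=O)C(F)(F)F)[C@@H](OC(=O)C(C)=C)C[C@@](C)(OC(C)=O)C(=O)CC/C(C)=C\CO[Si](c1ccccc1)(c1ccccc1)C(C)(C)C
F3 | step 11 | (2E) isomer of 24 | COC(=O)/C(COC(C)=O)=C(/OS(=O)(=O)C(F)(F)F)[C@@H](OC(=O)C(C)=C)C[C@@](C)(OC(C)=O)C(=O)CC/C(C)=C\CO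
F4 | step 11 | (2E) isomer of 25 | COC(=O)/C(COC(C)=O)=C(/OS(=O)(=O)C(F)(F)F)[C@@H](OC(=O)C(C)=C)C[C@@](C)(OC(C)=O)C(=O)CC/C(C)=C\C=O
F5 | step 11 | C7=C11 geometric isomer of F1, C6 cis to CH2OAc | C=C(C)C(=O)O[C@H]1C[C@@](C)(OC(C)=O)C(=O)CC/C(C)=C\[C@H](O)/C1=C(\COC(C)=O)C(=O)OC
F6 | step 15 | (4R,5R,6R,8S,10R)-10,13-diacetoxy-5-bromo-4-hydroxy-8-[(2-methylprop-2-enoyl)oxy]-1-oxogermacr-7(11)-en-6,12-olide | C=C(C)C(=O)O[C@H]1C[C@@](C)(OC(C)=O)C(=O)CC[C@@](C)(O)[C@H](Br)[C@@H]2OC(=O)C(COC(C)=O)=C12
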